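Ring A of the target is a phloroglucinol: oxygen sits on C5, C7 and C8a, and C8, which carries the chiral side chain, lies between two of them. The route therefore builds ring A from an open chain: C8 is the methylene next to the stereocenter in one arm of 3-phenylglutaric acid, extended by a masked triketide. In one operation, methoxide opens a 4-methoxy-2-pyranone and the chain carbanion (C8) closes onto the liberated ester carbon (C7), giving a 2-substituted 5-methoxyresorcinol with the stereocenter untouched. The precursor is the 6-alkyl-4-methoxy-2-pyranone whose spectator carboxyl is a tert-butyl ester, so that only one ester can be attacked.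

Key step: step 7

Assumption: the quinidine-derived catalyst of step 1 is taken to deliver the (S)-hemiester 2; if the sense of induction is the opposite, the quinine-derived pseudoenantiomer is used and nothing else changes.

Remark: the target and all intermediates from 3 onward are (R); hemiester 2 is (S) only because its CIP priorities differ, the spatial arrangement being the same throughout. A methyl ester on the spectator arm would offer the doubly activated carbanions of steps 4, 5 and 7 a six-membered Dieckmann closure, which is why that arm is carried as the tert-butyl ester.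

Step 1
Reactants: 1 3-phenylglutaric anhydride
Product: 2 (3S)-5-methoxy-5-oxo-3-phenylpentanoic acid
Conditions: MeOH (10 equiv), quinidine-derived 9-amino(9-deoxy)-epi-cinchona 3,5-bis(trifluoromethyl)benzenesulfonamide (C28H27F6N3O3S, 5 mol %), MTBE, rt; one recrystallization
Reagents that add atoms: methanol, CO
Why: Alcoholysis of a meso anhydride under bifunctional cinchona catalysis (quinuclidine activates methanol, the sulfonamide N–H binds one enantiotopic carbonyl) desymmetrizes 1 and sets the only stereocenter under catalyst control, the minor enantiomer being removed by crystallization.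

Step 2
Reactants: 2 (3S)-5-methoxy-5-oxo-3-phenylpentanoic acid
Product: 3 1-tert-butyl 5-methyl (3R)-3-phenylpentanedioate
Conditions: tert-butyl 2,2,2-trichloroacetimidate (2 equiv), CH2Cl2/cyclohexane, rt
Reagents that add atoms: tert-butyl 2,2,2-trichloroacetimidate, CC(C)(C)OC(=N)C(Cl)(Cl)Cl
Why: Imidate esterification (proton transfer, then capture of the tert-butyl cation by the carboxylate) leaves the methyl ester untouched and installs the hindered ester that serves as a non-electrophilic spectator in steps 4, 5 and 7; the stereocenter is β to both carbonyls and cannot epimerize.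

Step 3
Reactants: 3 1-tert-butyl 5-methyl (3R)-3-phenylpentanedioate
Product: 4 (3R)-5-tert-butoxy-5-oxo-3-phenylpentanoic acid
Conditions: LiOH·H2O (1.2 equiv), THF/H2O, 0 °C → rt; then 1 M HCl to pH 3
Reagents that add atoms: lithium hydroxide, [Li+].[OH-]
Why: Hydroxide saponifies the unhindered methyl ester far faster than the tert-butyl ester (selective ester hydrolysis), so the free acid now marks the arm that will become ring A.

Step 4
Reactants: 4 (3R)-5-tert-butoxy-5-oxo-3-phenylpentanoic acid; 5 methyl acetoacetate
Product: 7 1-tert-butyl 9-methyl (3R)-5,7-dioxo-3-phenylnonanedioate, via acyl imidazolide 6 (not isolated)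
Conditions: CDI (1.1 equiv), THF, rt; then added to 5 (2.5 equiv)/LiN(iPr)2 (5 equiv), THF, –78 → –20 °C; cold 1 M HCl
Reagents that add atoms: none
Why: The acid is activated as its N-acylimidazole and the more basic γ-carbon of the acetoacetate dianion is acylated (Weiler dianion C-acylation, a crossed Claisen condensation), the excess dianion absorbing the acidic proton of the product.

Step 5
Reactants: 7 1-tert-butyl 9-methyl (3R)-5,7-dioxo-3-phenylnonanedioate
Product: 8 tert-butyl (3R)-4-(4-hydroxy-2-oxo-2H-pyran-6-yl)-3-phenylbutanoate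
Conditions: DBU (1.5 equiv), toluene, 80 °C; cold 1 M HCl wash
Reagents that add atoms: none
Why: The enol oxygen of the outer ketone attacks the methyl ester in a 6-exo-trig lactonization to the 4-hydroxy-2-pyranone (standard DBU cyclization of 3,5-dioxo esters), while the tert-butyl ester is too hindered for a competing Dieckmann closure.

Step 6
Reactants: 8 tert-butyl (3R)-4-(4-hydroxy-2-oxo-2H-pyran-6-yl)-3-phenylbutanoate
Product: 9 tert-butyl (3R)-4-(4-methoxy-2-oxo-2H-pyran-6-yl)-3-phenylbutanoate
Conditions: Me2SO4 (1.2 equiv), K2CO3 (1.5 equiv), acetone, reflux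
Reagents that add atoms: dimethyl sulfate, COS(=O)(=O)OC
Why: The pyranone hydroxyl is a vinylogous carboxylic acid whose potassium salt is O-methylated by the hard electrophile mainly at the 4-oxygen (Williamson-type O-alkylation), the minor 2-methoxy-4-pyranone isomer being removed by chromatography.

Step 7
Reactants: 9 tert-butyl (3R)-4-(4-methoxy-2-oxo-2H-pyran-6-yl)-3-phenylbutanoate
Product: 11 tert-butyl (3R)-3-(2,6-dihydroxy-4-methoxyphenyl)-3-phenylpropanoate, via ring-opened keto ester 10 (not isolated)
Conditions: Mg(OMe)2 (3 equiv), MeOH, reflux, N2; then cold 1 M HCl to pH 4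
Reagents that add atoms: none
Why: Methoxide adds to the lactone carbonyl of 9 and opens the ring to keto ester 10, in which the enol ether stops the ester terminus from enolizing and so keeps it electrophilic, while magnesium holds the ketone and ester oxygens together. The enolate on the outer methylene of the ketone (the carbon next to the stereocenter, future C8) then attacks that ester (future C7, equivalent to C8a until step 8) in a Claisen condensation of Dieckmann type, a 6-exo-trig closure that expels methoxide, and the resulting 5-methoxycyclohexene-1,3-dione tautomerizes to the aromatic ring; the closest known reaction is the base-induced recyclization of 4-methoxy-6-methyl-2-pyranone to 5-methoxyresorcinol. No stereocenter is formed, and the existing one carries no acidic hydrogen because it is β to every carbonyl, so its configuration is carried through. The step needs C-acylation at the ester of the opened pyranone to win over reclosure to 9, which is reversible and only delays the reaction, and over attack of the more acidic C5 carbanion on the side-chain carboxyl, which is suppressed because that carboxyl is a hindered tert-butyl ester; aromatization to the phenoxide makes the desired closure irreversible. The two hydroxyls of 11 are interchanged by rotation of the ring, so later substitution has one constitutional outcome.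

Step 8
Reactants: 11 tert-butyl (3R)-3-(2,6-dihydroxy-4-methoxyphenyl)-3-phenylpropanoate
Product: 13 (4R)-6-acetyl-5-hydroxy-7-methoxy-4-phenyl-3,4-dihydro-2H-chromen-2-one, via hydroxy lactone 12 (not isolated)
Conditions: BF3·OEt2 (4 equiv), AcOH, rt, N2 sweep; then Ac2O (1.3 equiv), 60 °C; aq. NaOAc, 50 °C
Reagents that add atoms: acetic anhydride, CC(=O)OC(C)=O
Why: The Lewis acid cleaves the tert-butyl ester and the acid closes onto an ortho hydroxyl to dihydrocoumarin 12 (acid-catalyzed lactonization), whose remaining phenol directs Friedel–Crafts C-acetylation (Fries-type ortho delivery, product held as the BF2 chelate) to C6; an acetyl group entering at C8 instead would give the same compound 15 once the lactone is opened in step 9, because the two positions are equivalent in the open form.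

Step 9
Reactants: 13 (4R)-6-acetyl-5-hydroxy-7-methoxy-4-phenyl-3,4-dihydro-2H-chromen-2-one; 14 4-methoxybenzaldehyde
Product: 16 (3R)-3-{2,6-dihydroxy-4-methoxy-3-[(2E)-3-(4-methoxyphenyl)prop-2-enoyl]phenyl}-3-phenylpropanoic acid, via ring-opened acetophenone acid 15 (not isolated)
Conditions: KOH (50% aq., 15 equiv), EtOH, N2, rt, 48 h; then 1 M HCl to pH 3, 0 °C
Reagents that add atoms: potassium hydroxide, [K+].[OH-]
Why: Hydroxide first opens the lactone to the salt of 15, whose methyl ketone then undergoes Claisen–Schmidt condensation with the non-enolizable aldehyde and E1cB dehydration to the (E)-enone; the stereocenter has no acidic hydrogen and is unaffected.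

Step 10
Reactants: 16 (3R)-3-{2,6-dihydroxy-4-methoxy-3-[(2E)-3-(4-methoxyphenyl)prop-2-enoyl]phenyl}-3-phenylpropanoic acid
Product: 18 (3R)-3-[7-hydroxy-5-methoxy-2-(4-methoxyphenyl)-4-oxo-4H-chromen-8-yl]-3-phenylpropanoic acid, via flavanone acid 17 (not isolated)
Conditions: I2 (10 mol %), DMSO, 120 °C; aq. Na2S2O3; 1 M NaOH, rt, 15 min; 1 M HCl to pH 3, 0 °C
Reagents that add atoms: none
Why: The chelated hydroxyl, the only one ortho to the enone carbonyl because the other ortho position carries the methoxyl, adds to the enone (oxa-Michael) to flavanone 17, which is α-iodinated and loses HI while DMSO reoxidizes HI to I2 (iodine-catalyzed oxidative cyclization of 2'-hydroxychalcones), so only the 8-substituted flavone can form; the alkaline wash keeps the side chain as the open acid.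

Step 11
Reactants: 18 (3R)-3-[7-hydroxy-5-methoxy-2-(4-methoxyphenyl)-4-oxo-4H-chromen-8-yl]-3-phenylpropanoic acid
Product: 20 (3R)-3-[5,7-dihydroxy-2-(4-hydroxyphenyl)-4-oxo-4H-chromen-8-yl]-3-phenylpropanoic acid, via demethylated lactone 19 (not isolated)
Conditions: BBr3 (8 equiv), CH2Cl2, –78 °C → rt; H2O, 0 °C; then LiOH, THF/H2O, N2, rt; 1 M HCl to pH 3–4, 0 °C
Reagents that add atoms: lithium hydroxide, [Li+].[OH-]
Why: BBr3 cleaves both aryl methyl ethers (Lewis acid complexation, then SN2 attack of bromide on methyl, the 5-methoxyl assisted by chelation to the 4-carbonyl) and the acidic, dehydrating medium closes the side chain onto the 7-oxygen to lactone 19, which LiOH then saponifies; acidification only to pH 3–4 in the cold should release the open acid without relactonization.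

Compound list
1 | 3-phenylglutaric anhydride | O=C1CC(CC(=O)O1)c1ccccc1 | starting material
2 | (3S)-5-methoxy-5-oxo-3-phenylpentanoic acid | OC(=O)C[C@H](c1ccccc1)CC(=O)OC | intermediate
3 | 1-tert-butyl 5-methyl (3R)-3-phenylpentanedioate | CC(C)(C)OC(=O)C[C@H](c1ccccc1)CC(=O)OC | intermediate
4 | (3R)-5-tert-butoxy-5-oxo-3-phenylpentanoic acid | CC(C)(C)OC(=O)C[C@H](c1ccccc1)CC(=O)O | intermediate
5 | methyl acetoacetate | COC(=O)CC(C)=O | starting material
6 | tert-butyl (3R)-5-(1H-imidazol-1-yl)-5-oxo-3-phenylpentanoate (acyl imidazolide) | CC(C)(C)OC(=O)C[C@H](c1ccccc1)CC(=O)n1ccnc1 | intermediate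
7 | 1-tert-butyl 9-methyl (3R)-5,7-dioxo-3-phenylnonanedioate | CC(C)(C)OC(=O)C[C@H](c1ccccc1)CC(=O)CC(=O)CC(=O)OC | intermediate
8 | tert-butyl (3R)-4-(4-hydroxy-2-oxo-2H-pyran-6-yl)-3-phenylbutanoate | CC(C)(C)OC(=O)C[C@H](c1ccccc1)CC1=CC(O)=CC(=O)O1 | intermediate
9 | tert-butyl (3R)-4-(4-methoxy-2-oxo-2H-pyran-6-yl)-3-phenylbutanoate | CC(C)(C)OC(=O)C[C@H](c1ccccc1)CC1=CC(OC)=CC(=O)O1 | intermediate
10 | 9-tert-butyl 1-methyl (2E,7R)-3-methoxy-5-oxo-7-phenylnon-2-enedioate (ring-opened keto ester) | CC(C)(C)OC(=O)C[C@H](c1ccccc1)CC(=O)C/C(OC)=C\C(=O)OC | intermediate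
11 | tert-butyl (3R)-3-(2,6-dihydroxy-4-methoxyphenyl)-3-phenylpropanoate | CC(C)(C)OC(=O)C[C@H](c1ccccc1)c1c(O)cc(OC)cc1O | intermediate
12 | (4R)-5-hydroxy-7-methoxy-4-phenyl-3,4-dihydro-2H-chromen-2-one (hydroxy lactone) | O=C1C[C@H](c2ccccc2)c2c(O)cc(OC)cc2O1 | intermediate
13 | (4R)-6-acetyl-5-hydroxy-7-methoxy-4-phenyl-3,4-dihydro-2H-chromen-2-one | O=C1C[C@H](c2ccccc2)c2c(O)c(C(C)=O)c(OC)cc2O1 | intermediate
14 | 4-methoxybenzaldehyde | COc1ccc(C=O)cc1 | starting material
15 | (3R)-3-(3-acetyl-2,6-dihydroxy-4-methoxyphenyl)-3-phenylpropanoic acid (ring-opened acetophenone acid) | O=C(O)C[C@H](c1ccccc1)c1c(O)c(C(C)=O)c(OC)cc1O | intermediate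
16 | (3R)-3-{2,6-dihydroxy-4-methoxy-3-[(2E)-3-(4-methoxyphenyl)prop-2-enoyl]phenyl}-3-phenylpropanoic acid | O=C(O)C[C@H](c1ccccc1)c1c(O)c(C(=O)/C=C/c2ccc(OC)cc2)c(OC)cc1O | intermediate
17 | (3R)-3-[7-hydroxy-5-methoxy-2-(4-methoxyphenyl)-4-oxo-3,4-dihydro-2H-chromen-8-yl]-3-phenylpropanoic acid (flavanone acid, both C2 epimers) | O=C(O)C[C@H](c1ccccc1)c1c(O)cc(OC)c2C(=O)CC(c3ccc(OC)cc3)Oc12 | intermediate
18 | (3R)-3-[7-hydroxy-5-methoxy-2-(4-methoxyphenyl)-4-oxo-4H-chromen-8-yl]-3-phenylpropanoic acid | O=C(O)C[C@H](c1ccccc1)c1c(O)cc(OC)c2c(=O)cc(-c3ccc(OC)cc3)oc12 | intermediate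
19 | (10R)-5-hydroxy-2-(4-hydroxyphenyl)-10-phenyl-9,10-dihydro-4H,8H-pyrano[2,3-f]chromene-4,8-dione (demethylated lactone) | O=C1C[C@H](c2ccccc2)c2c(O1)cc(O)c3c(=O)cc(-c4ccc(O)cc4)oc23 | intermediate
20 | (3R)-3-[5,7-dihydroxy-2-(4-hydroxyphenyl)-4-oxo-4H-chromen-8-yl]-3-phenylpropanoic acid | O=C(O)C[C@H](c1ccccc1)c1c(O)cc(O)c2c(=O)cc(-c3ccc(O)cc3)oc12 | target

Total step count: 11. Longest linear sequence: 11 steps (1 to 20); 5 and 14 are commercial.

Steps most likely to fail

Step 7. The opened keto ester 10 may return to 9 faster than its hindered, β-branched carbanion acylates the ester, so that conversion stalls, or long heating with methoxide may begin to exchange the tert-butyl ester. The fallback brings ring A in ready-made by known chemistry. No route intermediate can supply an aromatic ring A, so it sets out from commercial 5-methoxyresorcinol instead of a numbered compound, and it comes back at 12.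
- Protection with MOMCl and iPr2NEt should give 1-methoxy-3,5-bis(methoxymethoxy)benzene F1.
- Directed ortho-lithiation between the two MOM ethers (n-BuLi, THF, 0 °C) and quenching with DMF should give 4-methoxy-2,6-bis(methoxymethoxy)benzaldehyde F2.
- Wittig olefination with Ph3P=CHCO2tBu should give tert-butyl (2E)-3-[4-methoxy-2,6-bis(methoxymethoxy)phenyl]prop-2-enoate F3.
- Asymmetric 1,4-addition of phenylboronic acid (Hayashi–Miyaura reaction; [RhCl(C2H4)2]2, chiral bicyclo[2.2.2]octadiene ligand of the enantiomer that gives the R product, aq. KOH, dioxane, 50 °C) should give tert-butyl (3R)-3-[4-methoxy-2,6-bis(methoxymethoxy)phenyl]-3-phenylpropanoate F4.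
- TFA in CH2Cl2 removes both MOM groups and the tert-butyl ester and closes the lactone to 12, which enters step 8 at the acetylation stage.

Step 9. After the lactone has opened, the ketone sits in a trianion whose para-phenoxide donates into the carbonyl, so enolization and condensation may be slow and the aldehyde may be lost to Cannizzaro disproportionation. The fallback is a Baker–Venkataraman sequence that uses no hydroxide until the end; it sets out from 13, replaces steps 9 and 10, and comes back at 18.
- O-Acylation of the chelated phenol with 4-methoxybenzoyl chloride (DBU, DMAP (cat.), CH2Cl2) should give (4R)-6-acetyl-7-methoxy-2-oxo-4-phenyl-3,4-dihydro-2H-chromen-5-yl 4-methoxybenzoate F5.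
- Base-induced acyl transfer from oxygen to the ketone enolate (LiN(SiMe3)2, THF, –78 → 0 °C) should give the 1,3-diketone (4R)-5-hydroxy-7-methoxy-6-[3-(4-methoxyphenyl)-3-oxopropanoyl]-4-phenyl-3,4-dihydro-2H-chromen-2-one F6.
- Cyclodehydration (H2SO4 (cat.), AcOH, 90 °C) should give the lactone-fused flavone (10R)-5-methoxy-2-(4-methoxyphenyl)-10-phenyl-9,10-dihydro-4H,8H-pyrano[2,3-f]chromene-4,8-dione F7.
- Brief treatment with 1 M NaOH and cold acidification opens the lactone to 18; material whose lactone opened earlier converges at the same point.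

Step 4. Proton transfer from the acidic product or from the α-methylene of 6 may quench the dianion before C-acylation, giving low conversion and self-condensation. The fallback is the dioxinone route; it sets out from 4, replaces steps 4 and 5, and comes back at 8.
- Imidazolide 6, made as before, acylates the lithium dienolate of 2,2,6-trimethyl-4H-1,3-dioxin-4-one (LiN(SiMe3)2, THF, –78 °C) at the 6-methyl carbon, which should give tert-butyl (3R)-6-(2,2-dimethyl-4-oxo-4H-1,3-dioxin-6-yl)-5-oxo-3-phenylhexanoate F8.
- Heating in toluene at 110 °C expels acetone, and the acylketene is captured by the enol oxygen of the ketone to give hydroxypyranone 8 directly.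

Further compounds
F1 | step 7 | 1-methoxy-3,5-bis(methoxymethoxy)benzene | COCOc1cc(OC)cc(OCOC)c1
F2 | step 7 | 4-methoxy-2,6-bis(methoxymethoxy)benzaldehyde | COCOc1cc(OC)cc(OCOC)c1C=O
F3 | step 7 | tert-butyl (2E)-3-[4-methoxy-2,6-bis(methoxymethoxy)phenyl]prop-2-enoate | CC(C)(C)OC(=O)/C=C/c1c(OCOC)cc(OC)cc1OCOC
F4 | step 7 | tert-butyl (3R)-3-[4-methoxy-2,6-bis(methoxymethoxy)phenyl]-3-phenylpropanoate | CC(C)(C)OC(=O)C[C@H](c1ccccc1)c1c(OCOC)cc(OC)cc1OCOC
F5 | step 9 | (4R)-6-acetyl-7-methoxy-2-oxo-4-phenyl-3,4-dihydro-2H-chromen-5-yl 4-methoxybenzoate | O=C1C[C@H](c2ccccc2)c2c(OC(=O)c3ccc(OC)cc3)c(C(C)=O)c(OC)cc2O1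
F6 | step 9 | (4R)-5-hydroxy-7-methoxy-6-[3-(4-methoxyphenyl)-3-oxopropanoyl]-4-phenyl-3,4-dihydro-2H-chromen-2-one | O=C1C[C@H](c2ccccc2)c2c(O)c(C(=O)CC(=O)c3ccc(OC)cc3)c(OC)cc2O1
F7 | step 9 | (10R)-5-methoxy-2-(4-methoxyphenyl)-10-phenyl-9,10-dihydro-4H,8H-pyrano[2,3-f]chromene-4,8-dione | O=C1C[C@H](c2ccccc2)c2c(O1)cc(OC)c3c(=O)cc(-c4ccc(OC)cc4)oc23
F8 | step 4 | tert-butyl (3R)-6-(2,2-dimethyl-4-oxo-4H-1,3-dioxin-6-yl)-5-oxo-3-phenylhexanoate | CC(C)(C)OC(=O)C[C@H](c1ccccc1)CC(=O)CC1=CC(=O)OC(C)(C)O1
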